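**Assumptions (one line each)**
- Mycalazal 20 has no stereocentres. Its only stereo-elements are three Z C=C bonds, so "single enantiomer" is moot and the task is to retain all-Z geometry.
- (11Z,14Z,17Z)-Eicosatrienoic acid (ω3-20:3) is treated as a purchasable starting material.

**Retrosynthetic overview**
1. Target **1** is disconnected at the pyrrole C5–CH2 bond by a radical C–H alkylation (Minisci-type) of pyrrole-2-carbaldehyde **3** with the primary C19 radical from decarboxylation of redox-active ester **2**.
2. **2** comes from the all-Z skipped-triene C20 acid **4** and N-hydroxyphthalimide **5**.
3. The pyrrole is bought intact, so no ring is formed. The three Z alkenes come pre-set in **4** and are never touched.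

---

**Step 1**
Reactants: **4** (11Z,14Z,17Z)-eicosa-11,14,17-trienoic acid; **5** N-hydroxyphthalimide
Product: **2** N-(acyloxy)phthalimide of **4**
Conditions: DIC, cat. DMAP, CH2Cl2, 0 °C → rt, 3 h, dark, Ar
Reagents that add atoms: N-hydroxyphthalimide, O=C1c2ccccc2C(=O)N1O (DIC is only the dehydrating agent and leaves as urea)
Why: Carbodiimide (Steglich-type) esterification gives the redox-active ester under neutral, mild conditions that leave the Z-triene untouched, and no new stereo-element is created.

**Step 2**
Reactants: **2** NHPI ester; **3** 1H-pyrrole-2-carbaldehyde (3 equiv)
Product: **1** Mycalazal 20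
Conditions: fac-Ir(ppy)3 (2 mol%), DMA (0.1 M), blue LEDs (455 nm), 25 °C, Ar, 16 h
Reagents that add atoms: none (CO2 and phthalimide are the by-products)
Why: Excited Ir(ppy)3 reduces the NHPI ester by single-electron transfer, which releases CO2 and phthalimide anion and gives the primary C19 radical; this nucleophilic radical adds to C5 of the pyrrole (the δ-position of the vinylogous enal), and Ir(IV) then oxidises the captodative adduct radical, with loss of H+, to rearomatise.
Proposed new method: This is a decarboxylative Minisci-type C–H alkylation applied to an N–H pyrrole-2-carbaldehyde bearing a skipped all-Z triene. The closest known reactions are Ir-photoredox decarboxylative alkylation of heteroarenes with NHPI esters and nucleophilic-radical addition to electron-poor heteroarenes. The Z geometry survives because the reductive (not oxidative) radical generation avoids oxidising the bis-allylic polyene, because Ir(ppy)3 triplet energy is far below that needed to isomerise isolated alkenes, and because the radical sits 9 carbons from the first alkene. The new bond is sp2–sp3 and creates no stereocentre.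

---

**Checks**
- Structure: the chain is pyrrole–(CH2)9–CH=CH–CH2–CH=CH–CH2–CH=CH–CH2CH3, all Z, with CHO at C2 and the chain at C5 of a free N–H pyrrole. This matches the target SMILES.
- Carbon count: acid **4** has C1 (COOH) plus 9 CH2, so decarboxylation leaves a radical with 9 CH2 before the first alkene, as required.
- Atom balance, step 2: **2** + **3** → **1** + CO2 + phthalimide.
- Functional groups: the aldehyde, the free N–H and the three Z alkenes all survive both steps.
- Stereo-elements: the Z alkenes are carried unchanged from **4**, so nothing is scrambled.

---

**Compound list**

| No. | Name | SMILES | Role |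
|---|---|---|---|
| 1 | Mycalazal 20 | CC/C=C\C/C=C\C/C=C\CCCCCCCCCc1ccc(C=O)[nH]1 | target |
| 2 | N-[(11Z,14Z,17Z)-eicosa-11,14,17-trienoyloxy]phthalimide | CC/C=C\C/C=C\C/C=C\CCCCCCCCCC(=O)ON1C(=O)c2ccccc2C1=O | intermediate |
| 3 | 1H-pyrrole-2-carbaldehyde | O=Cc1ccc[nH]1 | starting material |
| 4 | (11Z,14Z,17Z)-eicosa-11,14,17-trienoic acid | CC/C=C\C/C=C\C/C=C\CCCCCCCCCC(=O)O | starting material |
| 5 | N-hydroxyphthalimide | O=C1c2ccccc2C(=O)N1O | starting material |

**Total step count:** 2
**Longest linear sequence:** 2 steps (4 → 2 → 1)

**Three most likely failure points**
1. **Step 2, C5 versus C3 regioselectivity and low conversion of the radical addition to neutral pyrrole-2-carbaldehyde.**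
   Fallback: use Ni-catalysed decarboxylative (reductive) cross-coupling of **2** with commercial 5-bromo-1-Boc-pyrrole-2-carbaldehyde (Zn, NiCl2·glyme/bipyridine), then remove the Boc group. This swaps radical addition for a metal-controlled C(sp2)–C(sp3) bond.
2. **Step 2, chemoselectivity: hydrogen-atom abstraction from the bis-allylic CH2 groups or polyene autoxidation competing with radical addition.**
   Fallback: abandon the radical union and use the polar route, a Z-selective Wittig reaction between (3Z,6Z)-nona-3,6-dienyl-PPh3 Br and 10-(5-formylpyrrol-2-yl)decanal (or a suitably protected form of it).
3. **Step 1, activation and handling: the NHPI ester is light-sensitive and the triene is prone to autoxidation, and the pyrrole N–H could acylate in step 2.**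
   Fallback: reduce acid **4** to the alcohol, convert it to the primary iodide, and use the iodide as the radical or Ni-coupling precursor. This avoids the active ester entirely.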